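Ring A (the only ring) is numbered C1–C2–C3–C4(Me2)–C5(H)–C10(Me); C5 carries the 3-oxobutyl arm (C6–C8) and C10 the 3-methyl-6-oxohexanoate arm (C9, C11–C15) that ends in the 1-acyl-3-acetyl glyceride.
Late disconnections: acetate opening of a glycidyl ester made with (S)-glycidol; the C9–C11 ketone bond by Negishi acylation of a ring A acyl chloride with an alkylzinc from methyl hydrogen (R)-3-methylglutarate; the C5–H and C6–C7 bonds by hydroboration of a C5 exocyclic methylene and alkylation of the borane with bromoacetone.
Ring A is formed once, in the key step: a one-flask α,α'-annulation of the SAMP hydrazone of an acyclic β-keto ester with 1-chloro-3-iodopropane makes the C1–C10 bond and then the C3–C4 bond, and with them both quaternary carbons, the ring and the C10 stereocentre.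
Enabling feature: C5 is the single ring CH lying between the two quaternary ring carbons C4 (CMe2) and C10 (C(Me)–C9=O); taken back to a C5 carbonyl (as its hydrazone) it makes C10 and C4 the two α-carbons of one ketone, C10 being activated a second time by the C9 ester, so the three ring methylenes C1–C3 can arrive as a propane-1,3-diyl dielectrophile.
Stereocontrol: C10 by the auxiliary, C5 by C10 (hydroboration opposite the axial ester), C13 and the glycerol carbinol from purchased enantiopure building blocks.

Key step: step 3

Assumption: the lithiated SAMP hydrazone of the β-keto ester is taken to alkylate with the usual facial sense of SAMP azaenolates, with the ester cis to the metalated nitrogen, which leads to the R quaternary centre; if the opposite sense were found, RAMP would replace SAMP and nothing else would change.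

Step 1
Reactants: 1 tert-butyl propanoate; 2 2-methylpropanoyl chloride
Product: 3 tert-butyl 2,4-dimethyl-3-oxopentanoate (racemic at C2)
Conditions: 1 (2.0 equiv), LiN(i-Pr)2 (2.0 equiv), THF, −78 °C; then 2 (1.0 equiv), −78 → 0 °C; aq NH4Cl
Reagents that add atoms: none
Why: Crossed Claisen acylation of a preformed lithium ester enolate by an acid chloride, in which the second equivalent of enolate deprotonates the β-keto ester as it forms and so prevents diacylation; the α-stereocentre is formed racemic and is erased by metalation in step 3.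

Step 2
Reactants: 3 tert-butyl 2,4-dimethyl-3-oxopentanoate; 4 (2S)-2-(methoxymethyl)pyrrolidin-1-amine (SAMP)
Product: 5 tert-butyl 3-{[(2S)-2-(methoxymethyl)pyrrolidin-1-yl]imino}-2,4-dimethylpentanoate (C=N geometry and C2 configuration not defined)
Conditions: 4 (1.1 equiv), TsOH·H2O (cat), cyclohexane, reflux, Dean–Stark
Reagents that add atoms: none
Why: Acid-catalysed condensation of the ketone with the N-amino group of SAMP under azeotropic water removal (hydrazone formation); the tert-butyl ester resists aminolysis, and the C=N geometry and α-configuration do not matter because both are lost on metalation.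

Step 3
Reactants: 5 tert-butyl 3-{[(2S)-2-(methoxymethyl)pyrrolidin-1-yl]imino}-2,4-dimethylpentanoate; 6 1-chloro-3-iodopropane
Product: 8 tert-butyl (1R)-2-{[(2S)-2-(methoxymethyl)pyrrolidin-1-yl]imino}-1,3,3-trimethylcyclohexane-1-carboxylate, via chloropropyl hydrazone 7 (not isolated)
Conditions: LiN(i-Pr)2 (1.1 equiv), THF, −78 °C; 6 (1.1 equiv), −78 → −20 °C; then LiN(i-Pr)2 (2.0 equiv), DMPU, −78 → 25 °C
Reagents that add atoms: none
Why: Proposed new method: LiN(i-Pr)2 removes the doubly activated α-hydrogen of 5 to give an ester-chelated lithium azaenolate that is C-alkylated by the iodide end of 6 (SN2) to give 7, and a second charge of base then metalates the only α-hydrogen left, the isopropyl methine, so that the new azaenolate displaces chloride intramolecularly; both events are hydrazone azaenolate alkylations, and what is new is running them in one flask on a β-keto ester hydrazone so that a fully substituted azaenolate closes the ring. The closest known reaction types are the Enders SAMP-hydrazone α-alkylation (which gives α-quaternary β-keto esters and α,α'-bisalkylated ketones) and the α,α'-annulation of ketone enolates with 1,3-dihalopropanes. The cyclohexane closes in a 6-(enolendo)-exo-tet mode. The quaternary stereocentre is set in the first alkylation by the auxiliary, whose methoxymethyl arm chelates lithium and leaves one face of the planar azaenolate open, which is expected to give the R centre when the ester sits cis to the metalated nitrogen, whereas the gem-dimethyl carbon made in the ring closure is not stereogenic. The step needs iodide-over-chloride chemoselectivity (leaving-group difference at low temperature), C- over N-alkylation (normal for lithium azaenolates) and ring closure over elimination or intermolecular alkylation (six-membered transition state, no other acidic site), and the fully alkylated centre cannot epimerise afterwards.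

Step 4
Reactants: 8 tert-butyl (1R)-2-{[(2S)-2-(methoxymethyl)pyrrolidin-1-yl]imino}-1,3,3-trimethylcyclohexane-1-carboxylate
Product: 9 tert-butyl (1R)-1,3,3-trimethyl-2-oxocyclohexane-1-carboxylate
Conditions: O3, CH2Cl2, −78 °C; N2 purge
Reagents that add atoms: ozone, [O-][O+]=O
Why: Ozonolysis of the C=N bond is the standard racemisation-free cleavage of SAMP hydrazones and, being sterically undemanding, should work where hydrolysis of this doubly neopentyl hydrazone would not; the quaternary stereocentre cannot epimerise.

Step 5
Reactants: 9 tert-butyl (1R)-1,3,3-trimethyl-2-oxocyclohexane-1-carboxylate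
Product: 10 tert-butyl (1R)-1,3,3-trimethyl-2-methylidenecyclohexane-1-carboxylate
Conditions: Cp2TiMe2 (2.5 equiv), toluene, 70 °C, dark
Reagents that add atoms: dimethyltitanocene (Petasis reagent), C[Ti](C)(C1C=CC=C1)C1C=CC=C1
Why: Petasis methylenation, in which thermally generated Cp2Ti=CH2 adds to the ketone by [2+2] cycloaddition and cycloreversion under non-basic conditions, so the non-enolisable β-keto ester is spared the retro-Claisen cleavage that basic ylides could cause and the more hindered, less electrophilic tert-butyl ester is left alone.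

Step 6
Reactants: 10 tert-butyl (1R)-1,3,3-trimethyl-2-methylidenecyclohexane-1-carboxylate; 11 1-bromopropan-2-one
Product: 13 tert-butyl (1R,2S)-1,3,3-trimethyl-2-(3-oxobutyl)cyclohexane-1-carboxylate, via B-alkyl-9-BBN adduct 12 (not isolated)
Conditions: 9-BBN (1.2 equiv), THF, 65 °C; then 11 (1.2 equiv), potassium 2,6-di-tert-butylphenoxide (1.2 equiv), THF, 0 → 25 °C
Reagents that add atoms: none
Why: Brown hydroboration followed by the α-bromo ketone alkylation of B-alkyl-9-BBN reagents: boron adds to the terminal CH2 and hydrogen to the ring carbon from the face opposite the axial tert-butoxycarbonyl group and the syn-axial ring methyl (the chair that avoids a methyl/methyl syn-diaxial contact, as the carboxyls prefer in Kemp's triacid), which sets the ring CH as S with the new arm cis to the ester, and the potassium enolate of bromoacetone then adds to boron, the primary B-alkyl group migrates with loss of bromide, and protonation of the boron enolate gives the methyl ketone.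

Step 7
Reactants: 13 tert-butyl (1R,2S)-1,3,3-trimethyl-2-(3-oxobutyl)cyclohexane-1-carboxylate
Product: 14 (1R,2S)-1,3,3-trimethyl-2-(3-oxobutyl)cyclohexane-1-carboxylic acid
Conditions: CF3CO2H/CH2Cl2 (1:2), 0 → 25 °C
Reagents that add atoms: none
Why: Acidolysis of the tert-butyl ester by alkyl–oxygen cleavage (loss of isobutene) frees the hindered acid without any attack at the neopentyl-type carbonyl; the ketone and both stereocentres are inert to these conditions.

Step 8
Reactants: 15 (3R)-5-methoxy-3-methyl-5-oxopentanoic acid (methyl hydrogen (R)-3-methylglutarate)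
Product: 16 methyl (3R)-5-hydroxy-3-methylpentanoate
Conditions: BH3·SMe2 (1.1 equiv), THF, −10 → 20 °C; MeOH quench
Reagents that add atoms: none
Why: Borane reduces a carboxylic acid through its acyloxyborane much faster than it reduces an ester, so only the free acid terminus is reduced; the stereocentre is not involved.

Step 9
Reactants: 16 methyl (3R)-5-hydroxy-3-methylpentanoate
Product: 17 methyl (3S)-5-iodo-3-methylpentanoate
Conditions: I2, PPh3, imidazole, CH2Cl2, 0 → 25 °C
Reagents that add atoms: iodine, II
Why: Appel-type iodination of the primary alcohol by SN2 displacement of the oxyphosphonium group at CH2, done promptly to forestall lactonisation; the stereocentre is untouched and only its descriptor changes by priority.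

Step 10
Reactants: 14 (1R,2S)-1,3,3-trimethyl-2-(3-oxobutyl)cyclohexane-1-carboxylic acid; 17 methyl (3S)-5-iodo-3-methylpentanoate
Product: 20 methyl (3R)-3-methyl-6-oxo-6-[(1R,2S)-1,3,3-trimethyl-2-(3-oxobutyl)cyclohexyl]hexanoate, via acyl chloride 18 (not isolated), via alkylzinc iodide 19 (not isolated)
Conditions: 14, 1-chloro-N,N,2-trimethylprop-1-en-1-amine (Ghosez reagent), CH2Cl2, 0 → 25 °C; 17, Zn dust, LiCl, THF, 40 °C; combine, Pd(PPh3)4 (5 mol %), THF, 25 °C
Reagents that add atoms: none
Why: Negishi acylation, in which the acid is converted to its acyl chloride under neutral conditions (no α-hydrogen, so no ketene), the primary iodide inserts zinc to give an ester-tolerant alkylzinc, and palladium-catalysed acyl–alkyl coupling gives the ketone; organozincs do not add to the methyl ketone, the ester or the product, and no stereocentre is touched.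

Step 11
Reactants: 20 methyl (3R)-3-methyl-6-oxo-6-[(1R,2S)-1,3,3-trimethyl-2-(3-oxobutyl)cyclohexyl]hexanoate
Product: 21 (3R)-3-methyl-6-oxo-6-[(1R,2S)-1,3,3-trimethyl-2-(3-oxobutyl)cyclohexyl]hexanoic acid
Conditions: LiOH·H2O (2 equiv), THF/H2O (3:1), 0 °C; then 1 M HCl to pH 3
Reagents that add atoms: lithium hydroxide, [Li+].[OH-]
Why: Saponification of the unhindered methyl ester by acyl–oxygen cleavage at low temperature; the ketone next to the quaternary carbon is shielded, and the short cold exposure should keep aldol reaction of the 1,6-diketone from competing.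

Step 12
Reactants: 21 (3R)-3-methyl-6-oxo-6-[(1R,2S)-1,3,3-trimethyl-2-(3-oxobutyl)cyclohexyl]hexanoic acid; 22 [(2S)-oxiran-2-yl]methanol ((S)-glycidol)
Product: 23 [(2R)-oxiran-2-yl]methyl (3R)-3-methyl-6-oxo-6-[(1R,2S)-1,3,3-trimethyl-2-(3-oxobutyl)cyclohexyl]hexanoate
Conditions: 22 (1.2 equiv), DCC (1.1 equiv), DMAP (0.1 equiv), CH2Cl2, 0 → 25 °C
Reagents that add atoms: none
Why: Steglich esterification acylates the primary hydroxyl of glycidol under neutral conditions that leave the epoxide and both ketones intact; the oxirane stereocentre is not involved and its descriptor changes to R only by priority.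

Step 13
Reactants: 23 [(2R)-oxiran-2-yl]methyl (3R)-3-methyl-6-oxo-6-[(1R,2S)-1,3,3-trimethyl-2-(3-oxobutyl)cyclohexyl]hexanoate; 24 acetic acid
Product: 25 (2R)-3-(acetyloxy)-2-hydroxypropyl (3R)-3-methyl-6-oxo-6-[(1R,2S)-1,3,3-trimethyl-2-(3-oxobutyl)cyclohexyl]hexanoate (CNP0140002.2)
Conditions: 24 (3 equiv), n-Bu4NOAc (10 mol %), toluene, 60 °C
Reagents that add atoms: none
Why: Carboxylate-catalysed SN2 opening of the terminal epoxide by acetic acid at the unsubstituted carbon, the known route from glycidyl esters to 1,3-diacylglycerols; the C–O bond at the stereocentre is not broken, so the secondary carbinol should be obtained with the required R configuration.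

Compound list
1 | tert-butyl propanoate | CCC(=O)OC(C)(C)C | starting material
2 | 2-methylpropanoyl chloride | CC(C)C(Cl)=O | starting material
3 | tert-butyl 2,4-dimethyl-3-oxopentanoate (racemic) | CC(C)C(=O)C(C)C(=O)OC(C)(C)C | intermediate
4 | (2S)-2-(methoxymethyl)pyrrolidin-1-amine (SAMP) | COC[C@@H]1CCCN1N | starting material
5 | tert-butyl 3-{[(2S)-2-(methoxymethyl)pyrrolidin-1-yl]imino}-2,4-dimethylpentanoate | COC[C@@H]1CCCN1N=C(C(C)C)C(C)C(=O)OC(C)(C)C | intermediate
6 | 1-chloro-3-iodopropane | ClCCCI | starting material
7 | tert-butyl (2R)-2-(3-chloropropyl)-3-{[(2S)-2-(methoxymethyl)pyrrolidin-1-yl]imino}-2,4-dimethylpentanoate | COC[C@@H]1CCCN1N=C(C(C)C)[C@@](C)(CCCCl)C(=O)OC(C)(C)C | intermediate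
8 | tert-butyl (1R)-2-{[(2S)-2-(methoxymethyl)pyrrolidin-1-yl]imino}-1,3,3-trimethylcyclohexane-1-carboxylate | COC[C@@H]1CCCN1N=C1C(C)(C)CCC[C@@]1(C)C(=O)OC(C)(C)C | intermediate
9 | tert-butyl (1R)-1,3,3-trimethyl-2-oxocyclohexane-1-carboxylate | O=C1C(C)(C)CCC[C@@]1(C)C(=O)OC(C)(C)C | intermediate
10 | tert-butyl (1R)-1,3,3-trimethyl-2-methylidenecyclohexane-1-carboxylate | C=C1C(C)(C)CCC[C@@]1(C)C(=O)OC(C)(C)C | intermediate
11 | 1-bromopropan-2-one (bromoacetone) | CC(=O)CBr | starting material
12 | tert-butyl (1R,2S)-2-[(9-borabicyclo[3.3.1]nonan-9-yl)methyl]-1,3,3-trimethylcyclohexane-1-carboxylate | C1CCC2CCCC1B2C[C@H]1C(C)(C)CCC[C@@]1(C)C(=O)OC(C)(C)C | intermediate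
13 | tert-butyl (1R,2S)-1,3,3-trimethyl-2-(3-oxobutyl)cyclohexane-1-carboxylate | CC(=O)CC[C@H]1C(C)(C)CCC[C@@]1(C)C(=O)OC(C)(C)C | intermediate
14 | (1R,2S)-1,3,3-trimethyl-2-(3-oxobutyl)cyclohexane-1-carboxylic acid | CC(=O)CC[C@H]1C(C)(C)CCC[C@@]1(C)C(=O)O | intermediate
15 | (3R)-5-methoxy-3-methyl-5-oxopentanoic acid (methyl hydrogen (R)-3-methylglutarate) | OC(=O)C[C@@H](C)CC(=O)OC | starting material
16 | methyl (3R)-5-hydroxy-3-methylpentanoate | OCC[C@@H](C)CC(=O)OC | intermediate
17 | methyl (3S)-5-iodo-3-methylpentanoate | ICC[C@@H](C)CC(=O)OC | intermediate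
18 | (1R,2S)-1,3,3-trimethyl-2-(3-oxobutyl)cyclohexane-1-carbonyl chloride | CC(=O)CC[C@H]1C(C)(C)CCC[C@@]1(C)C(Cl)=O | intermediate
19 | iodo[(3S)-5-methoxy-3-methyl-5-oxopentyl]zinc | I[Zn]CC[C@@H](C)CC(=O)OC | intermediate
20 | methyl (3R)-3-methyl-6-oxo-6-[(1R,2S)-1,3,3-trimethyl-2-(3-oxobutyl)cyclohexyl]hexanoate | CC(=O)CC[C@H]1C(C)(C)CCC[C@@]1(C)C(=O)CC[C@@H](C)CC(=O)OC | intermediate
21 | (3R)-3-methyl-6-oxo-6-[(1R,2S)-1,3,3-trimethyl-2-(3-oxobutyl)cyclohexyl]hexanoic acid | CC(=O)CC[C@H]1C(C)(C)CCC[C@@]1(C)C(=O)CC[C@@H](C)CC(=O)O | intermediate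
22 | [(2S)-oxiran-2-yl]methanol ((S)-glycidol) | OC[C@H]1CO1 | starting material
23 | [(2R)-oxiran-2-yl]methyl (3R)-3-methyl-6-oxo-6-[(1R,2S)-1,3,3-trimethyl-2-(3-oxobutyl)cyclohexyl]hexanoate | CC(=O)CC[C@H]1C(C)(C)CCC[C@@]1(C)C(=O)CC[C@@H](C)CC(=O)OC[C@H]1CO1 | intermediate
24 | acetic acid | CC(=O)O | starting material
25 | (2R)-3-(acetyloxy)-2-hydroxypropyl (3R)-3-methyl-6-oxo-6-[(1R,2S)-1,3,3-trimethyl-2-(3-oxobutyl)cyclohexyl]hexanoate (CNP0140002.2) | CC(=O)CC[C@H]1C(C)(C)CCC[C@@]1(C)C(=O)CC[C@@H](C)CC(=O)OC[C@H](O)COC(C)=O | target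

Total step count: 13
Longest linear sequence: 11 steps (steps 1–7 and 10–13; steps 8 and 9 prepare the side-chain iodide).

Steps most likely to fail

1. Step 3 (bears the label). The second metalation may be slow, because the tetrasubstituted azaenolate is strained against the neighbouring quaternary carbon and the N-amino group, so elimination of HCl or simple recovery of 7 could compete with ring closure. The fallback uses known chemistry and sets out from 5: only the first alkylation is run (LiN(i-Pr)2, 6, THF, −78 → 0 °C) and 7 is isolated. Ozonolysis (O3, CH2Cl2, −78 °C) should then remove the auxiliary to give tert-butyl (2R)-2-(3-chloropropyl)-2,4-dimethyl-3-oxopentanoate F1. The ring is closed through the potassium enolate of the isopropyl ketone (KN(SiMe3)2, NaI cat, THF, −78 → 25 °C), a 6-(enolendo)-exo-tet ketone alkylation, which comes back to the route at 9.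

2. Step 5. Olefination may not take place at the doubly neopentyl carbonyl, or the ester may begin to react on prolonged heating. The fallback sets out from 9 and brings in the whole side arm by carbonyl addition instead. The organocerium reagent from 2-(2-bromoethyl)-2-methyl-1,3-dioxolane (Mg; CeCl3, THF, −78 °C) should give the tertiary alcohol tert-butyl (1R)-2-hydroxy-1,3,3-trimethyl-2-[2-(2-methyl-1,3-dioxolan-2-yl)ethyl]cyclohexane-1-carboxylate F2. Dehydration (SOCl2, pyridine, 0 °C), possible only toward the side chain, should give the exocyclic alkene tert-butyl (1R)-1,3,3-trimethyl-2-[2-(2-methyl-1,3-dioxolan-2-yl)ethylidene]cyclohexane-1-carboxylate F3. Hydrogenation (H2, Pd/C, EtOAc) from the face opposite the axial ester should give tert-butyl (1R,2S)-1,3,3-trimethyl-2-[2-(2-methyl-1,3-dioxolan-2-yl)ethyl]cyclohexane-1-carboxylate F4. CF3CO2H/H2O/CH2Cl2 then cleaves the tert-butyl ester and the dioxolane together and comes back to the route at 14.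

3. Step 6. Ate-complex formation or 1,2-migration at the β-branched B-alkyl group may be slow, giving protodeboronation instead, and facial selectivity in the hydroboration may be incomplete. The fallback sets out from 10 and builds the arm by carbonyl olefination. Hydroboration–oxidation (9-BBN, THF; NaBO3·4H2O) should give the primary alcohol tert-butyl (1R,2S)-2-(hydroxymethyl)-1,3,3-trimethylcyclohexane-1-carboxylate F5, at which stage a minor diastereomer can be removed. Oxidation with Dess–Martin periodinane should give the aldehyde tert-butyl (1R,2S)-2-formyl-1,3,3-trimethylcyclohexane-1-carboxylate F6. Wittig reaction with 1-(triphenylphosphoranylidene)propan-2-one (toluene, 80 °C) should give the enone tert-butyl (1R,2S)-1,3,3-trimethyl-2-[(1E)-3-oxobut-1-en-1-yl]cyclohexane-1-carboxylate F7. Hydrogenation of the C=C bond (H2, Pd/C, EtOAc) comes back to the route at 13.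

Further compounds
F1 | step 3 | tert-butyl (2R)-2-(3-chloropropyl)-2,4-dimethyl-3-oxopentanoate | CC(C)C(=O)[C@@](C)(CCCCl)C(=O)OC(C)(C)C
F2 | step 5 | tert-butyl (1R)-2-hydroxy-1,3,3-trimethyl-2-[2-(2-methyl-1,3-dioxolan-2-yl)ethyl]cyclohexane-1-carboxylate | CC1(OCCO1)CCC1(O)C(C)(C)CCC[C@@]1(C)C(=O)OC(C)(C)C
F3 | step 5 | tert-butyl (1R)-1,3,3-trimethyl-2-[2-(2-methyl-1,3-dioxolan-2-yl)ethylidene]cyclohexane-1-carboxylate | CC1(OCCO1)CC=C1C(C)(C)CCC[C@@]1(C)C(=O)OC(C)(C)C
F4 | step 5 | tert-butyl (1R,2S)-1,3,3-trimethyl-2-[2-(2-methyl-1,3-dioxolan-2-yl)ethyl]cyclohexane-1-carboxylate | CC1(OCCO1)CC[C@H]1C(C)(C)CCC[C@@]1(C)C(=O)OC(C)(C)C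
F5 | step 6 | tert-butyl (1R,2S)-2-(hydroxymethyl)-1,3,3-trimethylcyclohexane-1-carboxylate | OC[C@H]1C(C)(C)CCC[C@@]1(C)C(=O)OC(C)(C)C
F6 | step 6 | tert-butyl (1R,2S)-2-formyl-1,3,3-trimethylcyclohexane-1-carboxylate | O=C[C@H]1C(C)(C)CCC[C@@]1(C)C(=O)OC(C)(C)C
F7 | step 6 | tert-butyl (1R,2S)-1,3,3-trimethyl-2-[(1E)-3-oxobut-1-en-1-yl]cyclohexane-1-carboxylate | CC(=O)/C=C/[C@H]1C(C)(C)CCC[C@@]1(C)C(=O)OC(C)(C)C
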